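**Plan**

1. Retrosynthesis: the two aryl O–C(=O) lactone bonds are cut first, giving an achiral all-cis cyclobutane diester bis-phenol. Next the cyclobutane bond C3–C4′ (3,4-dihydrocoumarin numbering) is cut and an oxygen is put back on C4′, which gives a 2-pyrone. The pyrone is cut at C4–C5 and O1–C2 into a β-keto ester and an arylpropiolate, both made from one chroman aldehyde.
2. Enabling feature: the cyclobutane carbons C3, C4, C3′, C4′ carry carbonyl, aryl, carbonyl, aryl in alternation. They are C3, C4, C5, C6 of a 4,6-diaryl-2-pyrone-5-carboxylate, whose ring oxygen on C6 has no counterpart in the target and is removed reductively.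
3. Forward ring order: chromene → chroman → 2-pyrone → cyclobutene with β-lactone bridge (photochemical 4π closure) → cyclobutane → two δ-lactones → both chromenes restored with DDQ.
4. Stereochemistry: the electrocyclisation forces cis fusion. Hydrogenation anti to the lactone bridge and invertive Pd hydrogenolysis of the benzylic C–O bond put all four substituents on one face (meso). A chiral phosphoric acid then decides which ester each phenol closes onto and so sets the absolute configuration (3S,4R,3′S,4′R).

Key step: step 9

Assumption: the sense of induction of the phosphoric acid in step 12 cannot be predicted for this substrate; the TRIP antipode that gives 19 is meant, and first experiments would settle the choice.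

**Route**

Step 1
Reactants: 1 2,4-dihydroxybenzaldehyde; 2 3-methylbut-2-enal
Product: 3 5-hydroxy-2,2-dimethyl-2H-chromene-6-carbaldehyde
Conditions: pyridine, 140 °C
Reagents that add atoms: none
Why: Knoevenagel-type condensation of the enal at C3 of the resorcinol followed by oxa-6π electrocyclisation onto the free 4-OH should give the angular chromene, the 2-OH being held back by its hydrogen bond to the aldehyde.

Step 2
Reactants: 3 5-hydroxy-2,2-dimethyl-2H-chromene-6-carbaldehyde
Product: 4 5-hydroxy-2,2-dimethylchromane-6-carbaldehyde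
Conditions: H2 (1 atm), 10% Pd/C, Ph2S (cat.), EtOAc, rt
Reagents that add atoms: none
Why: Chemoselective catalytic hydrogenation should saturate the styrene-type chromene double bond while the sulfide-moderated catalyst leaves the hydrogen-bonded aryl aldehyde intact.

Step 3
Reactants: 4 5-hydroxy-2,2-dimethylchromane-6-carbaldehyde
Product: 5 5-(benzyloxy)-2,2-dimethylchromane-6-carbaldehyde
Conditions: BnBr, K2CO3, DMF, 60 °C
Reagents that add atoms: benzyl bromide, BrCc1ccccc1
Why: Williamson etherification of the chelated phenol is routine in a warm polar solvent, and the benzyl ether is later removed in the same hydrogenation that reduces the photoproduct.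

Step 4
Reactants: 5 5-(benzyloxy)-2,2-dimethylchromane-6-carbaldehyde
Product: 6 tert-butyl 3-[5-(benzyloxy)-2,2-dimethylchroman-6-yl]-3-hydroxypropanoate (racemic)
Conditions: LDA, t-BuOAc, THF, −78 °C; then 5; aqueous work-up
Reagents that add atoms: tert-butyl acetate, CC(=O)OC(C)(C)C
Why: Aldol addition of the lithium enolate of tert-butyl acetate to the non-enolisable aryl aldehyde gives the β-hydroxy ester, whose stereocentre is removed in the next step.

Step 5
Reactants: 6 tert-butyl 3-[5-(benzyloxy)-2,2-dimethylchroman-6-yl]-3-hydroxypropanoate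
Product: 7 tert-butyl 3-[5-(benzyloxy)-2,2-dimethylchroman-6-yl]-3-oxopropanoate
Conditions: Dess–Martin periodinane (1.2 equiv), CH2Cl2, 0 °C to rt
Reagents that add atoms: none
Why: Dess–Martin oxidation of the benzylic secondary alcohol should give the β-keto ester under neutral conditions that spare the benzyl ether and the tert-butyl ester.

Step 6
Reactants: 5 5-(benzyloxy)-2,2-dimethylchromane-6-carbaldehyde
Product: 8 5-(benzyloxy)-6-(2,2-dibromoethenyl)-2,2-dimethylchromane
Conditions: CBr4, PPh3, CH2Cl2, 0 °C
Reagents that add atoms: carbon tetrabromide, BrC(Br)(Br)Br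
Why: First stage of the Corey–Fuchs reaction, a Wittig-type dibromo-olefination of the aryl aldehyde.

Step 7
Reactants: 8 5-(benzyloxy)-6-(2,2-dibromoethenyl)-2,2-dimethylchromane
Product: 10 methyl 3-[5-(benzyloxy)-2,2-dimethylchroman-6-yl]prop-2-ynoate, via lithium arylacetylide 9 (not isolated)
Conditions: n-BuLi (2.1 equiv), THF, −78 to 0 °C; then ClCO2Me, −78 °C to rt
Reagents that add atoms: methyl chloroformate, COC(=O)Cl
Why: Second stage of the Corey–Fuchs reaction, in which bromine–lithium exchange, Fritsch–Buttenberg–Wiechell rearrangement and deprotonation give the lithium acetylide, which is C-acylated by the chloroformate.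

Step 8
Reactants: 7 tert-butyl 3-[5-(benzyloxy)-2,2-dimethylchroman-6-yl]-3-oxopropanoate; 10 methyl 3-[5-(benzyloxy)-2,2-dimethylchroman-6-yl]prop-2-ynoate
Product: 12 tert-butyl 4,6-bis[5-(benzyloxy)-2,2-dimethylchroman-6-yl]-2-oxo-2H-pyran-5-carboxylate, via acyclic Michael adduct 11 (not isolated)
Conditions: t-BuOK (0.3 equiv), t-BuOH/THF, rt to 50 °C
Reagents that add atoms: none
Why: Classical base-mediated 2-pyrone annulation, in which Michael addition of the β-keto ester carbanion to the aryl-bearing carbon of the ynoate and lactonisation of the enol oxygen onto the methyl ester place the ynoate aryl at C4, the tert-butyl ester at C5 and the aroyl aryl at C6.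

Step 9
Reactants: 12 tert-butyl 4,6-bis[5-(benzyloxy)-2,2-dimethylchroman-6-yl]-2-oxo-2H-pyran-5-carboxylate
Product: 13 tert-butyl rac-(1R,4S)-1,5-bis[5-(benzyloxy)-2,2-dimethylchroman-6-yl]-3-oxo-2-oxabicyclo[2.2.0]hex-5-ene-6-carboxylate (cis-fused)
Conditions: hν (350–365 nm), degassed MeCN (5 mM), 0 °C, flow reactor
Reagents that add atoms: none
Why: Excitation of the 2-pyrone (π,π*) should trigger a disrotatory 4π electrocyclisation of the C3=C4–C5=C6 diene that forms the C3–C6 σ bond, the valence isomerisation known for 2-pyrone, alkyl-2-pyrones and coumalate esters. The cyclobutene closes by this 4π disrotatory mode, and the former pyrone C6–O1–C2(=O)–C3 unit becomes the β-lactone bridge without any new bond of its own. The two new stereocentres (C1 with aryl and oxygen, C4 with hydrogen) can only be cis because a bicyclo[2.2.0] skeleton cannot be trans-fused, so the relative configuration is set by geometry and the product is racemic. The step needs closure to win over ring opening to the ketene, reversion and secondary loss of CO2. The aprotic, non-nucleophilic solvent lets any ketene re-close, the long wavelength is absorbed by the pyrone but hardly by the cinnamate-like product, and low temperature with short residence time limits thermal reversion. The ortho-benzyloxy groups and the flanked C5 ester twist both aryl rings out of the pyrone plane so that excitation stays largely pyrone-localised, and the saturated chroman rings and benzyl ethers are photoinert here.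

Step 10
Reactants: 13 tert-butyl rac-(1R,4S)-1,5-bis[5-(benzyloxy)-2,2-dimethylchroman-6-yl]-3-oxo-2-oxabicyclo[2.2.0]hex-5-ene-6-carboxylate
Product: 16 all-cis 3-(tert-butoxycarbonyl)-2,4-bis(5-hydroxy-2,2-dimethylchroman-6-yl)cyclobutane-1-carboxylic acid (achiral), via saturated β-lactone 14 (not isolated), via all-cis dibenzyl ether acid 15 (not isolated)
Conditions: H2 (1 atm), 10% Pd/C, EtOAc/EtOH, 0 °C to rt; filtered and used cold
Reagents that add atoms: none
Why: Heterogeneous hydrogenation should add H2 to the strained cyclobutene anti to the lactone bridge, Pd hydrogenolysis of the tertiary benzylic lactone C–O bond proceeds with inversion so that this aryl group moves onto the face the lactone occupied, and the benzyl ethers are cleaved in the same operation, which gives the all-cis array with both carboxyl and both aryl groups on one face.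

Step 11
Reactants: 16 all-cis 3-(tert-butoxycarbonyl)-2,4-bis(5-hydroxy-2,2-dimethylchroman-6-yl)cyclobutane-1-carboxylic acid
Product: 17 di-tert-butyl all-cis-2,4-bis(5-hydroxy-2,2-dimethylchroman-6-yl)cyclobutane-1,3-dicarboxylate (meso)
Conditions: O-tert-butyl-N,N′-diisopropylisourea (3 equiv), CH2Cl2, rt
Reagents that add atoms: O-tert-butyl-N,N′-diisopropylisourea, CC(C)N=C(OC(C)(C)C)NC(C)C
Why: Isourea esterification transfers a tert-butyl group to the carboxylate without activating any acyl group, so the acid is esterified selectively over the two hindered phenols, no lactone forms prematurely and the stereocentres are untouched.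

Step 12
Reactants: 17 di-tert-butyl all-cis-2,4-bis(5-hydroxy-2,2-dimethylchroman-6-yl)cyclobutane-1,3-dicarboxylate
Product: 19 syn head-to-tail cyclobutane dimer of 3′,4′-dihydroseselin, (3S,4R,3′S,4′R), all four cyclobutane hydrogens cis, via mono-lactone 18 (not isolated)
Conditions: TRIP [3,3′-bis(2,4,6-triisopropylphenyl)-1,1′-binaphthyl-2,2′-diyl hydrogen phosphate] (10 mol%, antipode giving the 3S,4R,3′S,4′R bis-lactone), toluene, 40 °C
Reagents that add atoms: none
Why: Proposed new method: the chiral phosphoric acid should hold a phenol OH at its P=O oxygen while protonating one of the two enantiotopic tert-butyl ester carbonyls that flank this aryl group, so that acyl substitution with loss of tert-butanol closes the first δ-lactone enantioselectively and thereby fixes the absolute configuration of all four stereocentres, after which the second phenol has only one cis ester left to close onto; the closest known reaction type is the chiral-phosphoric-acid-catalysed desymmetrising lactonisation of prochiral di-tert-butyl diesters that carry a pendant hydroxyl group.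

Step 13
Reactants: 19 syn head-to-tail cyclobutane dimer of 3′,4′-dihydroseselin
Product: 21 CNP0167575.1, the syn head-to-tail cyclobutane dimer of seselin, (3S,4R,3′S,4′R), via mono-chromene 20 (not isolated)
Conditions: DDQ (3 equiv), 1,4-dioxane, reflux
Reagents that add atoms: none
Why: DDQ dehydrogenation of 2,2-dimethylchromans, known for dihydropyranocoumarins of the dihydroseselin type, removes hydride from the benzylic C4 methylene ortho to the ring ether oxygen and then the C3 proton, while the cyclobutane methine hydrogens on a strained ring flanked by lactone carbonyls should not be abstracted, so the four stereocentres remain.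

**Compound list**

1 | 2,4-dihydroxybenzaldehyde | O=Cc1ccc(O)cc1O | starting material
2 | 3-methylbut-2-enal | CC(C)=CC=O | starting material
3 | 5-hydroxy-2,2-dimethyl-2H-chromene-6-carbaldehyde | CC1(C)C=Cc2c(O1)ccc(C=O)c2O | intermediate
4 | 5-hydroxy-2,2-dimethylchromane-6-carbaldehyde | CC1(C)CCc2c(O1)ccc(C=O)c2O | intermediate
5 | 5-(benzyloxy)-2,2-dimethylchromane-6-carbaldehyde | CC1(C)CCc2c(O1)ccc(C=O)c2OCc1ccccc1 | intermediate
6 | tert-butyl 3-[5-(benzyloxy)-2,2-dimethylchroman-6-yl]-3-hydroxypropanoate (racemic) | CC1(C)CCc2c(O1)ccc(C(O)CC(=O)OC(C)(C)C)c2OCc1ccccc1 | intermediate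
7 | tert-butyl 3-[5-(benzyloxy)-2,2-dimethylchroman-6-yl]-3-oxopropanoate | CC1(C)CCc2c(O1)ccc(C(=O)CC(=O)OC(C)(C)C)c2OCc1ccccc1 | intermediate
8 | 5-(benzyloxy)-6-(2,2-dibromoethenyl)-2,2-dimethylchromane | CC1(C)CCc2c(O1)ccc(C=C(Br)Br)c2OCc1ccccc1 | intermediate
9 | lithium [5-(benzyloxy)-2,2-dimethylchroman-6-yl]acetylide (formed and consumed in step 7) | [Li]C#Cc1ccc2OC(C)(C)CCc2c1OCc1ccccc1 | intermediate
10 | methyl 3-[5-(benzyloxy)-2,2-dimethylchroman-6-yl]prop-2-ynoate | COC(=O)C#Cc1ccc2OC(C)(C)CCc2c1OCc1ccccc1 | intermediate
11 | 5-tert-butyl 1-methyl (2E)-4-[5-(benzyloxy)-2,2-dimethylchromane-6-carbonyl]-3-[5-(benzyloxy)-2,2-dimethylchroman-6-yl]pent-2-enedioate (Michael adduct, formed and consumed in step 8) | COC(=O)/C=C(/c1ccc2OC(C)(C)CCc2c1OCc1ccccc1)C(C(=O)c1ccc2OC(C)(C)CCc2c1OCc1ccccc1)C(=O)OC(C)(C)C | intermediate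
12 | tert-butyl 4,6-bis[5-(benzyloxy)-2,2-dimethylchroman-6-yl]-2-oxo-2H-pyran-5-carboxylate | O=C1C=C(c2ccc3OC(C)(C)CCc3c2OCc2ccccc2)C(C(=O)OC(C)(C)C)=C(c2ccc3OC(C)(C)CCc3c2OCc2ccccc2)O1 | intermediate
13 | tert-butyl rac-(1R,4S)-1,5-bis[5-(benzyloxy)-2,2-dimethylchroman-6-yl]-3-oxo-2-oxabicyclo[2.2.0]hex-5-ene-6-carboxylate (cis-fused; one enantiomer drawn) | O=C1O[C@]2(c3ccc4OC(C)(C)CCc4c3OCc3ccccc3)C(C(=O)OC(C)(C)C)=C(c3ccc4OC(C)(C)CCc4c3OCc3ccccc3)[C@H]12 | intermediate
14 | tert-butyl 1,5-bis[5-(benzyloxy)-2,2-dimethylchroman-6-yl]-3-oxo-2-oxabicyclo[2.2.0]hexane-6-carboxylate, racemic, cis-fused, 5-aryl and 6-ester on the lactone face (formed and consumed in step 10; one enantiomer drawn) | O=C1O[C@]2(c3ccc4OC(C)(C)CCc4c3OCc3ccccc3)[C@H](C(=O)OC(C)(C)C)[C@H](c3ccc4OC(C)(C)CCc4c3OCc3ccccc3)[C@H]12 | intermediate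
15 | all-cis 2,4-bis[5-(benzyloxy)-2,2-dimethylchroman-6-yl]-3-(tert-butoxycarbonyl)cyclobutane-1-carboxylic acid, achiral (formed and consumed in step 10) | OC(=O)[C@@H]1[C@H](c2ccc3OC(C)(C)CCc3c2OCc2ccccc2)[C@H](C(=O)OC(C)(C)C)[C@@H]1c1ccc2OC(C)(C)CCc2c1OCc1ccccc1 | intermediate
16 | all-cis 3-(tert-butoxycarbonyl)-2,4-bis(5-hydroxy-2,2-dimethylchroman-6-yl)cyclobutane-1-carboxylic acid (achiral) | OC(=O)[C@@H]1[C@H](c2ccc3OC(C)(C)CCc3c2O)[C@H](C(=O)OC(C)(C)C)[C@@H]1c1ccc2OC(C)(C)CCc2c1O | intermediate
17 | di-tert-butyl all-cis-2,4-bis(5-hydroxy-2,2-dimethylchroman-6-yl)cyclobutane-1,3-dicarboxylate (meso) | CC(C)(C)OC(=O)[C@@H]1[C@H](c2ccc3OC(C)(C)CCc3c2O)[C@H](C(=O)OC(C)(C)C)[C@@H]1c1ccc2OC(C)(C)CCc2c1O | intermediate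
18 | mono-lactone: 19 with one δ-lactone still open as tert-butyl ester and free phenol, all four cyclobutane hydrogens cis (formed and consumed in step 12) | CC1(C)CCc2c(ccc3c2OC(=O)[C@H]2[C@@H]3[C@@H](C(=O)OC(C)(C)C)[C@H]2c2ccc3OC(C)(C)CCc3c2O)O1 | intermediate
19 | syn head-to-tail cyclobutane dimer of 3′,4′-dihydroseselin, (3S,4R,3′S,4′R) in 3,4-dihydrocoumarin numbering, all four cyclobutane hydrogens cis | CC1(C)CCc2c(ccc3c2OC(=O)[C@H]2[C@@H]3[C@H]3C(=O)Oc4c5c(ccc4[C@H]32)OC(C)(C)CC5)O1 | intermediate
20 | mono-chromene: 19 with one chroman ring dehydrogenated (formed and consumed in step 13) | CC1(C)C=Cc2c(ccc3c2OC(=O)[C@H]2[C@@H]3[C@H]3C(=O)Oc4c5c(ccc4[C@H]32)OC(C)(C)CC5)O1 | intermediate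
21 | CNP0167575.1, syn head-to-tail cyclobutane dimer of seselin, (3S,4R,3′S,4′R), all four cyclobutane hydrogens cis | CC1(C)C=Cc2c(ccc3c2OC(=O)[C@H]2[C@@H]3[C@H]3C(=O)Oc4c5c(ccc4[C@H]32)OC(C)(C)C=C5)O1 | target

**Count and risks**

Total step count: 13. Longest linear sequence: 11 steps (1–3, then 4–5 or 6–7, then 8–13).

Step 12 (new method). The risk is low enantioselectivity: an uncatalysed or self-catalysed lactonisation may compete, and in the mono-lactone the free phenol may attack the neighbouring lactone carbonyl, which interconverts the two enantiomeric mono-lactones. The fallback uses known chemistry and sets out from 17. An achiral Brønsted acid (TsOH·H2O, toluene, 60 °C) should effect the same double lactonisation without stereocontrol. It would pass through the racemic mono-lactone, that is 18 and the mirror-image mono-lactone F1, to the racemate of 19 and the mirror-image bis-lactone F2. Preparative HPLC on a cellulose tris(3,5-dimethylphenylcarbamate) phase would then separate the enantiomers, and the route is rejoined at 19.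

Step 9. The risk is inefficient 4π closure of an aryl-conjugated excited state, with ring opening to the ketene, reversion to the pyrone or secondary photolytic loss of CO2 taking over. The fallback replaces the electrocyclisation by a [2+2] photodimerisation and sets out from 4. Wittig olefination with Ph3P=CHCO2Et in refluxing N,N-diethylaniline should give ethyl 3-(5-hydroxy-2,2-dimethylchroman-6-yl)prop-2-enoate F3, which isomerises and lactonises at that temperature to 3′,4′-dihydroseselin F4. Irradiation of F4 (above 300 nm) as its BF3·OEt2 complex in CH2Cl2, or in the crystal, should favour the syn head-to-tail dimer, as documented for simple coumarins; after separation from isomeric dimers this gives the racemate of 19 and F2. LiOH in THF/H2O opens both lactones of either enantiomer to the same meso all-cis 2,4-bis(5-hydroxy-2,2-dimethylchroman-6-yl)cyclobutane-1,3-dicarboxylic acid F5, liberated at 0 °C and pH 4–5. O-tert-Butyl-N,N′-diisopropylisourea converts F5 into 17, where the route continues.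

Step 10. The risk is poor facial selectivity in the alkene hydrogenation because the bridgehead aryl group shields the convex face, retention instead of inversion in the C–O hydrogenolysis, or lactonisation of the free acid before esterification. The fallback separates C–O cleavage from hydrogenation and sets out from 13. Pd(PPh3)4 (zerovalent palladium) with HCO2H/Et3N in THF should ionise the allylic, benzylic lactone C–O bond with inversion (Tsuji–Trost type) to a symmetrical π-allyl complex and deliver hydride from the metal face. This gives racemic 1,4-cis 2,4-bis[5-(benzyloxy)-2,2-dimethylchroman-6-yl]-3-(tert-butoxycarbonyl)cyclobut-2-ene-1-carboxylic acid F6. Hydrogenation of F6 (H2, 10% Pd/C, EtOAc) from the face opposite to the cis carboxyl and aryl groups, with O-debenzylation by way of 15, then gives 16.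

**Further compounds**

F1 | step 12 | mirror image of mono-lactone 18 | CC1(C)CCc2c(ccc3c2OC(=O)[C@@H]2[C@H]3[C@H](C(=O)OC(C)(C)C)[C@@H]2c2ccc3OC(C)(C)CCc3c2O)O1
F2 | step 12 | mirror image of bis-lactone 19, (3R,4S,3′R,4′S) | CC1(C)CCc2c(ccc3c2OC(=O)[C@@H]2[C@H]3[C@@H]3C(=O)Oc4c5c(ccc4[C@@H]32)OC(C)(C)CC5)O1
F3 | step 9 | ethyl 3-(5-hydroxy-2,2-dimethylchroman-6-yl)prop-2-enoate (E/Z) | CCOC(=O)C=Cc1ccc2OC(C)(C)CCc2c1O
F4 | step 9 | 3′,4′-dihydroseselin (8,8-dimethyl-9,10-dihydro-2H,8H-pyrano[2,3-f]chromen-2-one) | CC1(C)CCc2c(ccc3c2OC(=O)C=C3)O1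
F5 | step 9 | meso all-cis 2,4-bis(5-hydroxy-2,2-dimethylchroman-6-yl)cyclobutane-1,3-dicarboxylic acid | OC(=O)[C@@H]1[C@H](c2ccc3OC(C)(C)CCc3c2O)[C@H](C(=O)O)[C@@H]1c1ccc2OC(C)(C)CCc2c1O
F6 | step 10 | racemic 1,4-cis 2,4-bis[5-(benzyloxy)-2,2-dimethylchroman-6-yl]-3-(tert-butoxycarbonyl)cyclobut-2-ene-1-carboxylic acid (one enantiomer drawn) | OC(=O)[C@@H]1[C@H](c2ccc3OC(C)(C)CCc3c2OCc2ccccc2)C(C(=O)OC(C)(C)C)=C1c1ccc2OC(C)(C)CCc2c1OCc1ccccc1
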